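## Retrosynthetic overview

1. Numbering: benzofuran O1, C2, C3, C3a, C4–C7, C7a (ring A arene, ring B dihydrofuran). Ring C is the cyclohexane C1'–C6' (C1' carbinol on C2, C3' CHOH, C4' CHOMe). The target is 2S,3R,1'S,3'S,4'S with a 2,3-trans ring B.
2. Feature used: C2–O1 and C1'–OH sit on neighbouring carbons, C6' is bare, and C3'/C4' carry trans oxygens. Ring C is therefore the oxidation pattern of a cyclohexa-1,4-dien-1-yl group on a C2 carbinol, with C1'=C6' allylic to the C2 hydroxyl and C3'=C4' kept for later.
3. Late disconnections: C4'–OMe/C3'–OH come from diaxial methanolysis of a C3'–C4' epoxide placed by the C1' hydroxyl. O1–C2 (ring B) comes from 5-exo phenoxide opening of a C2–C1' epoxide made from the C2 mesylate, so C2 is inverted twice.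
4. Key disconnection: C1'–O comes from a C1'–C6' oxirane delivered by the C2 hydroxyl, followed by hydride at C6'. C2–C3 comes from an Evans syn aldol of the ring A arylacetyl imide with cyclohexa-1,4-diene-1-carbaldehyde.
5. Ring order: ring A is bought, then ring C by Diels–Alder (butadiene + methyl propiolate), the C1'–C6' oxirane, the C2–C1' oxirane, ring B, and the C3'–C4' oxirane.

Key step: step 13

Remark: the future O1 travels as an allyl ether. It must be freed beside an acid-labile C2–C1' epoxide, the C3'=C4' alkene and an easily oxidised para-alkyl guaiacol, which rules out acid, hydrogenolysis and quinone oxidants, whereas zerovalent palladium in basic methanol fits.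

Abbreviations: TBS = tert-butyldimethylsilyl. Ar = 2-(allyloxy)-3-methoxy-5-[3-(TBS-oxy)propyl]phenyl, whose C1 is the future C3a and whose C2 oxygen is the future O1.

## Route

Step 1
Reactants: 1 dihydroconiferyl alcohol (4-(3-hydroxypropyl)-2-methoxyphenol)
Product: 2 2-bromo-4-(3-hydroxypropyl)-6-methoxyphenol
Conditions: NBS (1.0 equiv), i-Pr2NH (10 mol %), CH2Cl2, 0 °C
Reagents that add atoms: N-bromosuccinimide, O=C1CCC(=O)N1Br
Why: Electrophilic aromatic bromination is steered by the free phenol, whose para carbon (C5) is blocked by the side chain, so the amine-relayed bromine goes to its only open ortho carbon, the future C3a.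

Step 2
Reactants: 2 2-bromo-4-(3-hydroxypropyl)-6-methoxyphenol
Product: 3 3-[4-(allyloxy)-3-bromo-5-methoxyphenyl]propan-1-ol
Conditions: allyl bromide (1.2 equiv), K2CO3, acetone, reflux
Reagents that add atoms: allyl bromide, C=CCBr
Why: In this Williamson ether synthesis carbonate deprotonates only the phenol, so the future O1 is masked while the aliphatic alcohol stays free.

Step 3
Reactants: 3 3-[4-(allyloxy)-3-bromo-5-methoxyphenyl]propan-1-ol
Product: 4 tert-butyl{3-[4-(allyloxy)-3-bromo-5-methoxyphenyl]propoxy}dimethylsilane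
Conditions: TBSCl, imidazole, CH2Cl2, rt
Reagents that add atoms: tert-butyldimethylsilyl chloride, CC(C)(C)[Si](C)(C)Cl
Why: Imidazole-promoted silylation of the primary alcohol removes the last acidic proton before metalation.

Step 4
Reactants: 4 aryl bromide; 5 oxirane (ethylene oxide)
Product: 7 2-Ar-ethan-1-ol, via aryllithium 6 (not isolated)
Conditions: n-BuLi (1.05 equiv), THF, −78 °C; BF3·OEt2 (1.2 equiv), 5 (3 equiv), −78 °C
Reagents that add atoms: none
Why: Bromine–lithium exchange and BF3-assisted SN2 opening of oxirane by the aryllithium install the two carbons that become C3 and its CH2OH, and the low temperature keeps the ortho-allyloxy aryllithium from adding to its own allyl group.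

Step 5
Reactants: 7 2-Ar-ethan-1-ol
Product: 9 2-Ar-acetic acid, via arylacetaldehyde 8 (not isolated)
Conditions: TEMPO (20 mol %), PhI(OAc)2 (2.5 equiv), MeCN–H2O 1:1, rt
Reagents that add atoms: water, O
Why: Oxoammonium (TEMPO) oxidation takes the primary alcohol through the aldehyde hydrate to the acid without touching the allyl ether, the silyl ether or the electron-rich arene.

Step 6
Reactants: 9 2-Ar-acetic acid; 10 (S)-4-benzyl-2-oxazolidinone
Product: 12 (S)-3-(Ar-acetyl)-4-benzyl-2-oxazolidinone, via mixed pivalic anhydride 11 (not isolated)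
Conditions: PivCl, Et3N, THF, −20 °C; then 10, LiCl, −20 °C → rt
Reagents that add atoms: none
Why: In this mixed-anhydride N-acylation the lithium-chelated oxazolidinone attacks the unhindered arylacetyl carbonyl rather than the pivaloyl one, so no strong base is needed.

Step 7
Reactants: 13 buta-1,3-diene; 14 methyl propiolate
Product: 15 methyl cyclohexa-1,4-diene-1-carboxylate
Conditions: toluene, BHT (1 mol %), sealed tube, 120 °C
Reagents that add atoms: none
Why: Thermal [4+2] Diels–Alder cycloaddition of the alkynoate closes ring C directly as the 1-acyl cyclohexa-1,4-diene, the alkyne carbons becoming C1' and C6', and no stereocentre is formed.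

Step 8
Reactants: 15 methyl cyclohexa-1,4-diene-1-carboxylate
Product: 16 (cyclohexa-1,4-dien-1-yl)methanol
Conditions: i-Bu2AlH (2.2 equiv), CH2Cl2, −78 °C → 0 °C
Reagents that add atoms: none
Why: 1,2-Reduction of the conjugated ester by two hydrides stops at the allylic alcohol and leaves both alkenes untouched.

Step 9
Reactants: 16 (cyclohexa-1,4-dien-1-yl)methanol
Product: 17 cyclohexa-1,4-diene-1-carbaldehyde
Conditions: Dess–Martin periodinane (1.1 equiv), CH2Cl2, 0 °C → rt, Ar; used at once
Reagents that add atoms: none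
Why: Dess–Martin oxidation is neutral and non-dehydrogenating, so the skipped diene should neither move into conjugation nor aromatise as it could on a metal oxide or under amine base.

Step 10
Reactants: 12 imide; 17 dienal
Product: 20 (S)-4-benzyl-3-[(2S,3S)-2-Ar-3-(cyclohexa-1,4-dien-1-yl)-3-hydroxypropanoyl]-2-oxazolidinone, via boron Z-enolate 18 (not isolated), via boron aldolate 19 (not isolated)
Conditions: Bu2BOTf (1.1 equiv), Et3N (1.3 equiv), CH2Cl2, −78 → 0 °C; 17, −78 → 0 °C; pH 7 buffer, MeOH, 30% H2O2, 0 °C
Reagents that add atoms: none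
Why: In the Evans syn aldol the Z-boron enolate reacts through a closed Zimmerman–Traxler chair on the face away from the benzyl group of the S auxiliary, which sets C3 and C2 together as the syn adduct with the spatial arrangement of C2–O and C3–aryl found in the target.

Step 11
Reactants: 20 syn aldol adduct
Product: 21 (1S,2R)-2-Ar-1-(cyclohexa-1,4-dien-1-yl)propane-1,3-diol
Conditions: LiBH4 (2 equiv), H2O (1.1 equiv), Et2O, 0 °C
Reagents that add atoms: none
Why: In this reductive auxiliary removal borohydride attacks the exocyclic imide carbonyl and takes it to the primary alcohol without touching C2, C3 or the diene, and the oxazolidinone is released for reuse.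

Step 12
Reactants: 21 diol
Product: 22 (1S,2R)-2-Ar-3-(TBS-oxy)-1-(cyclohexa-1,4-dien-1-yl)propan-1-ol (C2 S, C3 R)
Conditions: TBSCl (1.05 equiv), imidazole, CH2Cl2, 0 °C
Reagents that add atoms: tert-butyldimethylsilyl chloride, CC(C)(C)[Si](C)(C)Cl
Why: Silylation is sterically differentiated, so the primary hydroxyl reacts far faster than the hindered secondary allylic C2 hydroxyl, which must stay free as the directing group.

Step 13
Reactants: 22 dienyl carbinol
Product: 23 (1S,2R)-2-Ar-3-(TBS-oxy)-1-[(1S,6S)-7-oxabicyclo[4.1.0]hept-3-en-1-yl]propan-1-ol (erythro; C2 S, C3 R, C1' S, C6' S)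
Conditions: VO(acac)2 (5 mol %), t-BuOOH (5.5 M in decane, 1.2 equiv), CH2Cl2, 0 °C, Ar
Reagents that add atoms: tert-butyl hydroperoxide, CC(C)(C)OO
Why: VO(acac)2 is oxidised by t-BuOOH to a pentavalent vanadium alkoxide that binds both the C2 hydroxyl of 22 and tert-butyl peroxide, and the activated peroxide oxygen is handed to C1'=C6' in one concerted suprafacial step. The closest known reaction type is the vanadium-catalysed hydroxyl-directed epoxidation of secondary allylic alcohols that carry a substituent geminal to the carbinol, such as 1-(cyclohex-1-enyl)alkanols, which is erythro-selective. The one ring closed is the C1'–O–C6' oxirane, formed by syn oxygen-atom transfer in which both C–O bonds arise on the same alkene face, so it is necessarily cis-fused to ring C. C1' (S) is controlled by the C2 stereocentre, because the small O–C2–C1'=C6' dihedral angle required by the metal leaves one C2 substituent almost eclipsed with the C2' methylene, A(1,2) strain makes that substituent H rather than the bulky C3 branch, and the face then covered by the vanadate gives the erythro isomer, while C6' (S) follows from the cis fusion and is deleted in step 14. The step needs site selectivity among three alkenes, and only C1'=C6' is allylic to the bound hydroxyl, whereas C3'=C4' is bishomoallylic and held across the ring, the O-allyl alkene is remote, and unbound alkenes are nearly inert to this oxidant. Low temperature, a small excess of peroxide and exclusion of air are chosen to suppress hydrogen abstraction from the doubly allylic C2' and C5' methylenes and oxidation of the carbinol to the dienone.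

Step 14
Reactants: 23 epoxy alcohol
Product: 24 (1S)-1-[(1S,2R)-2-Ar-3-(TBS-oxy)-1-hydroxypropyl]cyclohex-3-en-1-ol (C2 S, C3 R, C1' S)
Conditions: LiAlH4 (2 equiv), THF, 0 °C → rt
Reagents that add atoms: none
Why: SN2 hydride opening of the trisubstituted epoxide occurs at the less substituted C6' by axial attack, so C1'–O is kept as a tertiary alcohol of unchanged configuration and the C6' stereocentre disappears.

Step 15
Reactants: 24 secondary/tertiary diol
Product: 26 (2R,3S)-2-[(1R)-1-Ar-2-(TBS-oxy)ethyl]-1-oxaspiro[2.5]oct-5-ene (C2 R, C3 R, C1' S), via C2 mesylate 25 (not isolated)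
Conditions: MsCl (1.2 equiv), Et3N, CH2Cl2, −10 °C; concentrate; K2CO3, MeOH, 0 °C → rt
Reagents that add atoms: none
Why: Chemoselective mesylation of the secondary C2 hydroxyl (the tertiary C1' hydroxyl is inert at this temperature) and Williamson-type 3-exo-tet displacement by the C1' alkoxide give the C2–C1' epoxide with inversion at C2 (S to R) and C1' untouched.

Step 16
Reactants: 26 spiro-epoxide
Product: 28 (2S,3R)-3-(TBS-oxymethyl)-5-[3-(TBS-oxy)propyl]-2-[(1S)-1-hydroxycyclohex-3-en-1-yl]-7-methoxy-2,3-dihydrobenzofuran, via free phenol epoxide 27 (not isolated)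
Conditions: Pd(PPh3)4 (5 mol %), K2CO3 (2 equiv), MeOH, rt → 50 °C
Reagents that add atoms: none
Why: In this Tsuji–Trost-type deallylation zerovalent palladium ionises the aryl allyl ether and methanol takes up the allyl unit, and the freed phenoxide then closes ring B by 5-exo-tet SN2 attack at secondary C2 rather than 6-endo at tertiary C1', which inverts C2 back to S and sets it trans to the C3 substituent, as in base-mediated closures of ortho-(2,3-epoxyalkyl)phenols.

Step 17
Reactants: 28 homoallylic tertiary alcohol
Product: 29 C3'–C4' epoxide of 28 cis to C1'–OH (2S,3R,1'S,3'S,4'R)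
Conditions: VO(acac)2 (5 mol %), t-BuOOH (1.5 equiv), CH2Cl2, 0 °C → rt
Reagents that add atoms: tert-butyl hydroperoxide, CC(C)(C)OO
Why: In this vanadium-catalysed hydroxyl-directed epoxidation of a cyclohex-3-en-1-ol the axial tertiary C1' hydroxyl (the large C2 substituent sits equatorial) carries the peroxo-vanadium to its own face, so the oxirane forms cis to C1'–OH, as known for tertiary cyclohex-3-enols such as terpinen-4-ol.

Step 18
Reactants: 29 cis-epoxy alcohol
Product: 31 target, via bis-silyl methoxy diol 30 (not isolated)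
Conditions: camphor-10-sulfonic acid (20 mol %), MeOH, 0 °C → rt
Reagents that add atoms: methanol, CO
Why: Acid-catalysed trans-diaxial (Fürst–Plattner) methanolysis is followed by acid methanolysis of the two primary silyl ethers, and with C1'–OH axial the only chair-like opening is attack of methanol at C4' anti to the oxirane, which gives C4'–OMe (S) trans to C3'–OH (S) and leaves C3'–OH cis to C1'–OH, the inductive pull of C1'–O also disfavouring charge at C3'.

## Compound list

1 | dihydroconiferyl alcohol, 4-(3-hydroxypropyl)-2-methoxyphenol | COc1cc(CCCO)ccc1O | starting material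
2 | 2-bromo-4-(3-hydroxypropyl)-6-methoxyphenol | COc1cc(CCCO)cc(Br)c1O | intermediate
3 | 3-[4-(allyloxy)-3-bromo-5-methoxyphenyl]propan-1-ol | C=CCOc1c(Br)cc(CCCO)cc1OC | intermediate
4 | TBS ether of 3 | C=CCOc1c(Br)cc(CCCO[Si](C)(C)C(C)(C)C)cc1OC | intermediate
5 | oxirane (ethylene oxide) | C1CO1 | starting material
6 | aryllithium Ar–Li (not isolated) | [Li]c1cc(CCCO[Si](C)(C)C(C)(C)C)cc(OC)c1OCC=C | intermediate
7 | 2-Ar-ethan-1-ol | OCCc1cc(CCCO[Si](C)(C)C(C)(C)C)cc(OC)c1OCC=C | intermediate
8 | 2-Ar-acetaldehyde (not isolated) | O=CCc1cc(CCCO[Si](C)(C)C(C)(C)C)cc(OC)c1OCC=C | intermediate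
9 | 2-Ar-acetic acid | OC(=O)Cc1cc(CCCO[Si](C)(C)C(C)(C)C)cc(OC)c1OCC=C | intermediate
10 | (S)-4-benzyl-2-oxazolidinone | O=C1N[C@@H](Cc2ccccc2)CO1 | starting material
11 | mixed anhydride of 9 and pivalic acid (not isolated) | CC(C)(C)C(=O)OC(=O)Cc1cc(CCCO[Si](C)(C)C(C)(C)C)cc(OC)c1OCC=C | intermediate
12 | (S)-3-(Ar-acetyl)-4-benzyl-2-oxazolidinone | O=C(Cc1cc(CCCO[Si](C)(C)C(C)(C)C)cc(OC)c1OCC=C)N1C(=O)OC[C@@H]1Cc1ccccc1 | intermediate
13 | buta-1,3-diene | C=CC=C | starting material
14 | methyl propiolate | C#CC(=O)OC | starting material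
15 | methyl cyclohexa-1,4-diene-1-carboxylate | COC(=O)C1=CCC=CC1 | intermediate
16 | (cyclohexa-1,4-dien-1-yl)methanol | OCC1=CCC=CC1 | intermediate
17 | cyclohexa-1,4-diene-1-carbaldehyde | O=CC1=CCC=CC1 | intermediate
18 | dibutylboron Z-enolate of 12 (not isolated) | CCCCB(CCCC)O/C(=C\c1cc(CCCO[Si](C)(C)C(C)(C)C)cc(OC)c1OCC=C)N1C(=O)OC[C@@H]1Cc1ccccc1 | intermediate
19 | dibutylboron aldolate (not isolated) | CCCCB(CCCC)O[C@H](C1=CCC=CC1)[C@H](c1cc(CCCO[Si](C)(C)C(C)(C)C)cc(OC)c1OCC=C)C(=O)N1C(=O)OC[C@@H]1Cc1ccccc1 | intermediate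
20 | syn aldol adduct, (2S,3S)-acyl chain on the S auxiliary | O[C@H](C1=CCC=CC1)[C@H](c1cc(CCCO[Si](C)(C)C(C)(C)C)cc(OC)c1OCC=C)C(=O)N1C(=O)OC[C@@H]1Cc1ccccc1 | intermediate
21 | (1S,2R)-2-Ar-1-(cyclohexa-1,4-dien-1-yl)propane-1,3-diol | O[C@H](C1=CCC=CC1)[C@H](c1cc(CCCO[Si](C)(C)C(C)(C)C)cc(OC)c1OCC=C)CO | intermediate
22 | key-step precursor, syn C2 carbinol with the cyclohexa-1,4-dienyl group (C2 S, C3 R) | O[C@H](C1=CCC=CC1)[C@H](c1cc(CCCO[Si](C)(C)C(C)(C)C)cc(OC)c1OCC=C)CO[Si](C)(C)C(C)(C)C | intermediate
23 | key-step product, erythro C1'–C6' epoxy alcohol (C2 S, C3 R, C1' S, C6' S) | O[C@H]([C@]12O[C@H]1CC=CC2)[C@H](c1cc(CCCO[Si](C)(C)C(C)(C)C)cc(OC)c1OCC=C)CO[Si](C)(C)C(C)(C)C | intermediate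
24 | C2/C1' diol with C3'=C4' intact (C2 S, C3 R, C1' S) | O[C@H]([C@]1(O)CCC=CC1)[C@H](c1cc(CCCO[Si](C)(C)C(C)(C)C)cc(OC)c1OCC=C)CO[Si](C)(C)C(C)(C)C | intermediate
25 | C2 mesylate of 24 (not isolated) | CS(=O)(=O)O[C@H]([C@]1(O)CCC=CC1)[C@H](c1cc(CCCO[Si](C)(C)C(C)(C)C)cc(OC)c1OCC=C)CO[Si](C)(C)C(C)(C)C | intermediate
26 | C2–C1' spiro-epoxide (C2 R, C3 R, C1' S) | O1[C@@H]([C@@]12CCC=CC2)[C@H](c1cc(CCCO[Si](C)(C)C(C)(C)C)cc(OC)c1OCC=C)CO[Si](C)(C)C(C)(C)C | intermediate
27 | free phenol of 26 (not isolated) | O1[C@@H]([C@@]12CCC=CC2)[C@H](c1cc(CCCO[Si](C)(C)C(C)(C)C)cc(OC)c1O)CO[Si](C)(C)C(C)(C)C | intermediate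
28 | trans-2,3-dihydrobenzofuran with the 1-hydroxycyclohex-3-enyl group (2S,3R,1'S) | COc1cc(CCCO[Si](C)(C)C(C)(C)C)cc2c1O[C@H]([C@]1(O)CCC=CC1)[C@H]2CO[Si](C)(C)C(C)(C)C | intermediate
29 | C3'–C4' epoxide cis to C1'–OH (2S,3R,1'S,3'S,4'R) | COc1cc(CCCO[Si](C)(C)C(C)(C)C)cc2c1O[C@H]([C@]1(O)CC[C@H]3O[C@H]3C1)[C@H]2CO[Si](C)(C)C(C)(C)C | intermediate
30 | bis-TBS ether of the target (not isolated) | COc1cc(CCCO[Si](C)(C)C(C)(C)C)cc2c1O[C@H]([C@]1(O)CC[C@H](OC)[C@@H](O)C1)[C@H]2CO[Si](C)(C)C(C)(C)C | intermediate
31 | (1S,3S,4S)-1-[(2S,3R)-3-(hydroxymethyl)-5-(3-hydroxypropyl)-7-methoxy-2,3-dihydrobenzofuran-2-yl]-4-methoxycyclohexane-1,3-diol | COc1cc(CCCO)cc2c1O[C@H]([C@]1(O)CC[C@H](OC)[C@@H](O)C1)[C@H]2CO | target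

## Step count and risks

Total step count: 18. Longest linear sequence: 15 (steps 1–6, then 10–18). The dienal branch (steps 7–9) joins at step 10.

**Step 13 (key step).**
- What may go wrong: the erythro preference may erode. Peroxy radicals may abstract hydrogen from the doubly allylic methylenes and so aromatise ring C. The carbinol may be over-oxidised to the dienone.
- Fallback: it sets out from 22 and comes back at 23, and replaces substrate control by reagent control in a Sharpless asymmetric epoxidation. Conditions are stoichiometric Ti(OiPr)4, L-(+)-diisopropyl tartrate, t-BuOOH, 4 Å sieves, CH2Cl2, −20 °C.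
- Why it should help: the S carbinol 22 has the configuration of the fast-reacting enantiomer for the L-(+)-tartrate complex, and that complex attacks the same C1'=C6' face. The pair is therefore matched and erythro-selective, and the colder ionic conditions spare the skipped diene. No new compound is made (F0).

**Step 15.**
- What may go wrong: sulfonylation of the hindered C2 hydroxyl may be sluggish. The sulfonate may ionise with help from the electron-rich ring A or from the allyl ether oxygen, which would close ring B early with a single inversion.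
- Fallback: it sets out from 24 and comes back at 26 by a Mitsunobu-type cyclodehydration (PPh3, DIAD, toluene, 0 °C → rt).
- Why it should help: the diol is taken up as a dioxaphosphorane, the less hindered C2–O becomes the oxyphosphonium leaving group, and C1'–O displaces it with inversion. No sulfonate ester ever accumulates. No new compound is made (F0).

**Step 18.**
- What may go wrong: regiocontrol may be lost if methanol attacks C3' through the other half-chair.
- Fallback: it sets out from 28 and comes back at 30, and fixes the regiochemistry by a tether.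
  - The C1' alkoxide (KHMDS, THF, −78 °C) is acylated with Boc2O to give the C1' tert-butyl carbonate F1.
  - mCPBA with NaHCO3 (CH2Cl2, 0 °C) attacks anti to the axial carbonate and gives the trans epoxide F2.
  - BF3·OEt2 (CH2Cl2, −78 °C) lets the carbonate carbonyl oxygen open the oxirane at C3' from the C1'–O face. This is a 1,3-diaxial, six-membered closure with loss of isobutene, and it gives the bridged cyclic carbonate alcohol F3, whose only free hydroxyl is at C4'.
  - MeOTf with 2,6-di-tert-butyl-4-methylpyridine gives the C4' methyl ether F4.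
  - K2CO3 in MeOH removes the carbonate to give 30, which is desilylated as in step 18.

## Further compounds

F0 | step 13 | none | none
F0 | step 15 | none | none
F1 | step 18 | C1' tert-butyl carbonate of 28 | COc1cc(CCCO[Si](C)(C)C(C)(C)C)cc2c1O[C@H]([C@]1(OC(=O)OC(C)(C)C)CCC=CC1)[C@H]2CO[Si](C)(C)C(C)(C)C
F2 | step 18 | C3'–C4' epoxide trans to the C1' carbonate | COc1cc(CCCO[Si](C)(C)C(C)(C)C)cc2c1O[C@H]([C@]1(OC(=O)OC(C)(C)C)CC[C@@H]3O[C@@H]3C1)[C@H]2CO[Si](C)(C)C(C)(C)C
F3 | step 18 | C1'/C3' bridged cyclic carbonate with free C4' hydroxyl | COc1cc(CCCO[Si](C)(C)C(C)(C)C)cc2c1O[C@H]([C@]13CC[C@H](O)[C@H](C1)OC(=O)O3)[C@H]2CO[Si](C)(C)C(C)(C)C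
F4 | step 18 | C4' methyl ether of F3 | COc1cc(CCCO[Si](C)(C)C(C)(C)C)cc2c1O[C@H]([C@]13CC[C@H](OC)[C@H](C1)OC(=O)O3)[C@H]2CO[Si](C)(C)C(C)(C)C
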